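**Retrosynthetic overview**
1. Rings A and B are bought, not built: phloroacetophenone 1 + prenyl bromide 2 (A ring), 5-iodovanillin 3 + prenylstannane 4 (B ring).
2. C–prenyl disconnections: double C-prenylation of 1 (through mono-prenyl ketone 5) gives ketone 6; Stille prenylation of 3 gives aldehyde 7.
3. Cα=Cβ disconnection: protecting-group-free aldol condensation of 6 + 7 (through aldol 8) gives the open chalcone 9.
4. O1–C2 disconnection (the only ring made, closed last): chalcone-isomerase-like enantioselective 6-endo oxa-Michael closure of 9 gives the (2S)-flavanone 10, so C2 is set in the final step and sees no further reagents.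
5. Ring order: A and B (purchased), then C (pyranone, last).

In step 4 whichever thiourea pseudo-enantiomer gives the 2S sense is taken; this is checked by CD (2S-flavanones: negative Cotton effect near 290 nm, positive near 330 nm).

**Route**

Step 1
Reactants: 1 2,4,6-trihydroxyacetophenone; 2 prenyl bromide (2.2 equiv)
Product: 6 1-[2,4,6-trihydroxy-3,5-bis(3-methylbut-2-en-1-yl)phenyl]ethanone, via mono-prenyl ketone 5 (not isolated)
Conditions: 10% aq KOH, 0 °C → rt, 4 h; acidic work-up, chromatography
Reagents that add atoms: prenyl bromide 2, CC(C)=CCBr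
Why: Phenoxide C-alkylation (C-prenylation of an ambident acylphloroglucinol phenolate): in water the oxygens are hydrogen-bond-solvated, so the allylic bromide is attacked in SN2 fashion by the two equivalent ring carbons (C3, then C5 of 5 in the same pot); O- and gem-dialkylated by-products are removed by chromatography and no stereocenter is formed.

Step 2
Reactants: 3 5-iodovanillin; 4 tributyl(3-methylbut-2-en-1-yl)stannane (1.2 equiv)
Product: 7 4-hydroxy-3-methoxy-5-(3-methylbut-2-en-1-yl)benzaldehyde (5-prenylvanillin)
Conditions: Pd(PPh3)4 (5 mol%), DMF, 90 °C, 12 h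
Reagents that add atoms: tributyl(3-methylbut-2-en-1-yl)stannane 4, CCCC[Sn](CCCC)(CCCC)CC=C(C)C
Why: Migita–Kosugi–Stille coupling: oxidative addition of Pd(0) into the aryl C–I bond, prenyl transfer from tin and reductive elimination at the less hindered allyl terminus give the linear prenyl arene at the only position ortho to the phenol, and the neutral conditions tolerate the free phenol and the aldehyde; no stereocenter is formed.

Step 3
Reactants: 6 1-[2,4,6-trihydroxy-3,5-bis(3-methylbut-2-en-1-yl)phenyl]ethanone; 7 5-prenylvanillin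
Product: 9 (E)-3-[4-hydroxy-3-methoxy-5-(3-methylbut-2-en-1-yl)phenyl]-1-[2,4,6-trihydroxy-3,5-bis(3-methylbut-2-en-1-yl)phenyl]prop-2-en-1-one, via aldol adduct 8 (not isolated)
Conditions: LiHMDS (6.5 equiv), THF, −78 °C → rt, 24 h; then cold 1 M HCl, 0 °C; rapid chromatography, store cold
Reagents that add atoms: none
Why: Claisen–Schmidt (crossed aldol) condensation through polylithiated species: excess LiHMDS turns 6 into its tris-phenoxide lithium enolate and 7 into its lithium phenoxide, the enolate adds to the non-enolisable aldehyde, and E1cB loss of hydroxide from 8 gives the conjugated (E)-enone, which stays open because the polyanion (B-ring 4-phenoxide pushing into the enone) disfavours oxa-Michael closure until the cold acidic quench; no stereocenter remains in 9.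

Step 4
Reactants: 9 the open chalcone
Product: 10 (2S)-5,7-dihydroxy-2-[4-hydroxy-3-methoxy-5-(3-methylbut-2-en-1-yl)phenyl]-6,8-bis(3-methylbut-2-en-1-yl)chroman-4-one (target)
Conditions: quinine- or quinidine-derived bifunctional thiourea [N-(3,5-bis(trifluoromethyl)phenyl)-N'-(9-deoxy-epi-quinin-9-yl or 9-deoxy-epi-quinidin-9-yl)thiourea, 10 mol%; the pseudo-enantiomer that furnishes (2S)-10], toluene, −20 °C, 48–72 h; silica plug (0.5% AcOH in eluent); recrystallise if the ee needs upgrading
Reagents that add atoms: none
Why: Proposed new method: a chalcone-isomerase-mimetic enantioselective 6-endo-trig intramolecular oxa-Michael addition in which the quinuclidine nitrogen deprotonates the free (non-chelated) ortho-phenol of the symmetric A ring, the thiourea hydrogen-bonds the s-cis enone carbonyl, and the chiral ion pair delivers the phenoxide to one face of C-β so that C2 is set as S (either ortho-OH gives the same product, and the non-polar cold medium suppresses the racemic background closure and retro-Michael racemisation); the closest known reaction type is the cinchona-thiourea-catalysed asymmetric oxa-Michael cyclisation of activated 2'-hydroxychalcones (alkylidene β-keto esters) to flavanones, together with cinchona-alkaloid-catalysed cyclisation of plain 2'-hydroxychalcones.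

**Compound list**
1 | 2,4,6-trihydroxyacetophenone (phloroacetophenone) | CC(=O)c1c(O)cc(O)cc1O | starting material
2 | prenyl bromide (1-bromo-3-methylbut-2-ene) | CC(C)=CCBr | starting material
3 | 5-iodovanillin (4-hydroxy-3-iodo-5-methoxybenzaldehyde) | COc1cc(C=O)cc(I)c1O | starting material
4 | tributyl(3-methylbut-2-en-1-yl)stannane | CCCC[Sn](CCCC)(CCCC)CC=C(C)C | starting material
5 | 1-[2,4,6-trihydroxy-3-(3-methylbut-2-en-1-yl)phenyl]ethanone (mono-prenyl ketone, not isolated) | CC(=O)c1c(O)cc(O)c(CC=C(C)C)c1O | intermediate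
6 | 1-[2,4,6-trihydroxy-3,5-bis(3-methylbut-2-en-1-yl)phenyl]ethanone | CC(=O)c1c(O)c(CC=C(C)C)c(O)c(CC=C(C)C)c1O | intermediate
7 | 4-hydroxy-3-methoxy-5-(3-methylbut-2-en-1-yl)benzaldehyde (5-prenylvanillin) | COc1cc(C=O)cc(CC=C(C)C)c1O | intermediate
8 | racemic 3-hydroxy-3-[4-hydroxy-3-methoxy-5-(3-methylbut-2-en-1-yl)phenyl]-1-[2,4,6-trihydroxy-3,5-bis(3-methylbut-2-en-1-yl)phenyl]propan-1-one (aldol adduct, formed as its polylithium salt, not isolated) | COc1cc(C(O)CC(=O)c2c(O)c(CC=C(C)C)c(O)c(CC=C(C)C)c2O)cc(CC=C(C)C)c1O | intermediate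
9 | (E)-3-[4-hydroxy-3-methoxy-5-(3-methylbut-2-en-1-yl)phenyl]-1-[2,4,6-trihydroxy-3,5-bis(3-methylbut-2-en-1-yl)phenyl]prop-2-en-1-one (chalcone) | COc1cc(/C=C/C(=O)c2c(O)c(CC=C(C)C)c(O)c(CC=C(C)C)c2O)cc(CC=C(C)C)c1O | intermediate
10 | (2S)-5,7-dihydroxy-2-[4-hydroxy-3-methoxy-5-(3-methylbut-2-en-1-yl)phenyl]-6,8-bis(3-methylbut-2-en-1-yl)chroman-4-one | COc1cc([C@@H]2CC(=O)c3c(O)c(CC=C(C)C)c(O)c(CC=C(C)C)c3O2)cc(CC=C(C)C)c1O | target

**Totals**
Total steps: 4. Longest linear sequence: 3 steps (1 → 6 → 9 → 10, or 3 → 7 → 9 → 10).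

**Three steps most likely to fail, with fallbacks**

Step 4 (enantioselective closure; risk of low ee from the facile racemic background cyclisation of a 2',6'-dihydroxychalcone). The fallback sets out from chalcone 9 and comes back at 10. Chalcone 9 is closed under thermodynamic control (NaOAc, EtOH, reflux) to the racemic flavanone F1. This is resolved by preparative chiral SFC on an amylose tris(3,5-dimethylphenylcarbamate) phase to give 10. The unwanted (2R)-flavanone F2 is re-racemised under the same NaOAc conditions (retro-oxa-Michael and re-closure) and fed back into the resolution.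

Step 3 (aldol condensation with every phenol free; risk of sluggish addition to the phenoxide-deactivated aldehyde). The fallback sets out from 6 and 7 and comes back at 9. MOMCl/iPr2NEt in CH2Cl2 converts 6 into the bis-MOM ketone F3, leaving the chelated 2-OH free, and converts 7 into the MOM-protected aldehyde F4. A classical Claisen–Schmidt condensation (KOH, EtOH/H2O, rt) joins them to the tris-MOM chalcone F5. Brief treatment with 3 M HCl in MeOH at rt–40 °C removes the three MOM groups to give 9, which is separated from any racemic flavanone or chroman formed.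

Step 1 (double C-prenylation; risk of low yield from O-, mono- and gem-alkylation). The fallback sets out from 1 and 2 and comes back at 6. O-Alkylation under K2CO3 in refluxing acetone gives the bis-prenyl ether F6. Montmorillonite K10 in CH2Cl2 at 0 °C → rt then promotes a double [1,3] O→C prenyl shift to the free ortho/para ring positions (C3 and C5), delivering 6 with normal (not reverse) prenyl groups.

**Further compounds**
F1 | step 4 | racemic 5,7-dihydroxy-2-[4-hydroxy-3-methoxy-5-(3-methylbut-2-en-1-yl)phenyl]-6,8-bis(3-methylbut-2-en-1-yl)chroman-4-one | COc1cc(C2CC(=O)c3c(O)c(CC=C(C)C)c(O)c(CC=C(C)C)c3O2)cc(CC=C(C)C)c1O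
F2 | step 4 | (2R)-5,7-dihydroxy-2-[4-hydroxy-3-methoxy-5-(3-methylbut-2-en-1-yl)phenyl]-6,8-bis(3-methylbut-2-en-1-yl)chroman-4-one | COc1cc([C@H]2CC(=O)c3c(O)c(CC=C(C)C)c(O)c(CC=C(C)C)c3O2)cc(CC=C(C)C)c1O
F3 | step 3 | 1-[2-hydroxy-4,6-bis(methoxymethoxy)-3,5-bis(3-methylbut-2-en-1-yl)phenyl]ethanone | CC(=O)c1c(O)c(CC=C(C)C)c(OCOC)c(CC=C(C)C)c1OCOC
F4 | step 3 | 3-methoxy-4-(methoxymethoxy)-5-(3-methylbut-2-en-1-yl)benzaldehyde | COCOc1c(OC)cc(C=O)cc1CC=C(C)C
F5 | step 3 | (E)-1-[2-hydroxy-4,6-bis(methoxymethoxy)-3,5-bis(3-methylbut-2-en-1-yl)phenyl]-3-[3-methoxy-4-(methoxymethoxy)-5-(3-methylbut-2-en-1-yl)phenyl]prop-2-en-1-one | COCOc1c(OC)cc(/C=C/C(=O)c2c(O)c(CC=C(C)C)c(OCOC)c(CC=C(C)C)c2OCOC)cc1CC=C(C)C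
F6 | step 1 | 1-[2-hydroxy-4,6-bis(3-methylbut-2-en-1-yloxy)phenyl]ethanone | CC(=O)c1c(O)cc(OCC=C(C)C)cc1OCC=C(C)C
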